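**Retrosynthetic overview**

1. Target 18 ⇐ silyl ether 17 ⇐ cyclohexadienyl 2‑bromoacrylate 14 + 3‑methylbutanoate: one palladium step closes the lactone (C3–C3a) and forms the key C4–O ester bond anti to palladium.
2. 14 ⇐ cyclohexadienol 12 ⇐ (Z)‑trienol 11 by ring‑closing metathesis (the carbocycle with its tetrasubstituted C5=C6 alkene).
3. 11 ⇐ ynal 8 by reagent‑controlled 2‑methylallylboration (sets C7a) and cis‑semihydrogenation.
4. 8 ⇐ (S)‑citronellal 1 by α‑methylenation, Corey–Fuchs homologation/formylation, and ozonolysis–reduction of the prenyl end to the protected primary alcohol.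
5. Ring order: six‑membered carbocycle first (metathesis), γ‑lactone second (palladium cascade).

Assumption: (S)‑(−)‑citronellal of high ee is the commercial chiral source; ring positions are given in 1‑benzofuran‑2‑one numbering (O1, C2, C3, C3a, C4 to C7, C7a); reagents are not numbered.

**Route**

Step 1
Reactants: 1 (S)-citronellal
Product: 2 (3S)-3,7-dimethyl-2-methylideneoct-6-enal
Conditions: 37% aq. HCHO, pyrrolidine (10 mol%), EtCO2H (10 mol%), i-PrOH, 45 °C
Reagents that add atoms: formaldehyde, C=O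
Why: Amine-catalysed Mannich condensation/elimination (α-methylenation of an aldehyde through its enamine) installs the C=CH2 unit, and the β-stereocentre is not involved and is retained.

Step 2
Reactants: 2 (3S)-3,7-dimethyl-2-methylideneoct-6-enal
Product: 3 (4S)-1,1-dibromo-4,8-dimethyl-3-methylidenenona-1,7-diene
Conditions: CBr4 (2 equiv), PPh3 (4 equiv), CH2Cl2, 0 °C
Reagents that add atoms: carbon tetrabromide, BrC(Br)(Br)Br
Why: Corey–Fuchs dibromo-olefination (Wittig reaction of Ph3P=CBr2) turns the enal into the 1,1-dibromodiene, a masked alkyne.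

Step 3
Reactants: 3 (4S)-1,1-dibromo-4,8-dimethyl-3-methylidenenona-1,7-diene
Product: 5 (4S)-7,7-dibromo-4-methyl-5-methylidenehept-6-en-1-ol, via aldehyde 4 (not isolated)
Conditions: O3, CH2Cl2/MeOH, −78 °C (Sudan Red 7B end point); then NaBH4, −78 → 0 °C
Reagents that add atoms: ozone, [O-][O+]=O
Why: Ozonolysis with reductive work-up, in which the electron-rich trisubstituted alkene should react well ahead of the 1,1-disubstituted alkene conjugated to the electron-poor dibromovinyl group, and NaBH4 reduces the aldehyde in the flask.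

Step 4
Reactants: 5 (4S)-7,7-dibromo-4-methyl-5-methylidenehept-6-en-1-ol
Product: 6 tert-butyl{[(4S)-7,7-dibromo-4-methyl-5-methylidenehept-6-en-1-yl]oxy}dimethylsilane
Conditions: TBSCl, imidazole, CH2Cl2, rt
Reagents that add atoms: tert-butyldimethylsilyl chloride, CC(C)(C)[Si](C)(C)Cl
Why: Standard silylation of a primary alcohol masks the terminal hydroxyl through the organolithium, acylation and palladium steps.

Step 5
Reactants: 6 tert-butyl{[(4S)-7,7-dibromo-4-methyl-5-methylidenehept-6-en-1-yl]oxy}dimethylsilane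
Product: 8 (5S)-8-[(tert-butyldimethylsilyl)oxy]-5-methyl-4-methylideneoct-2-ynal, via lithium acetylide 7 (not isolated)
Conditions: n-BuLi (2.2 equiv), THF, −78 °C; then DMF, −78 → 0 °C; aq. KH2PO4
Reagents that add atoms: N,N-dimethylformamide, CN(C)C=O
Why: Second stage of the Corey–Fuchs sequence (Br/Li exchange, Fritsch–Buttenberg–Wiechell rearrangement to the acetylide) followed by formylation with DMF gives the conjugated ynal.

Step 6
Reactants: 8 (5S)-8-[(tert-butyldimethylsilyl)oxy]-5-methyl-4-methylideneoct-2-ynal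
Product: 10 (4R,8S)-11-[(tert-butyldimethylsilyl)oxy]-2,8-dimethyl-7-methylideneundec-1-en-5-yn-4-ol, via borinate ester 9 (not isolated)
Conditions: (+)-Ipc2BOMe, 2-methylallylmagnesium chloride, Et2O, 0 °C → rt; then 8, −78 °C; then NaOH, H2O2
Reagents that add atoms: (+)-B-(2-methylallyl)diisopinocampheylborane, CC(=C)CB([C@H]1C[C@H]2C[C@@H]([C@@H]1C)C2(C)C)[C@H]1C[C@H]2C[C@@H]([C@@H]1C)C2(C)C
Why: Brown asymmetric allylboration through a chair transition state, in which the (+)-Ipc2B reagent delivers the 2-methylallyl group to the Re face of the ynal and so sets the (R)-carbinol (future C7a) under reagent control, independent of the remote side-chain centre.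

Step 7
Reactants: 10 (4R,8S)-11-[(tert-butyldimethylsilyl)oxy]-2,8-dimethyl-7-methylideneundec-1-en-5-yn-4-ol
Product: 11 (4R,5Z,8S)-11-[(tert-butyldimethylsilyl)oxy]-2,8-dimethyl-7-methylideneundeca-1,5-dien-4-ol
Conditions: H2 (1 atm), Pd/CaCO3 poisoned with Pb(OAc)2, quinoline, EtOAc, rt
Reagents that add atoms: none
Why: Lindlar semihydrogenation adds H2 syn to the alkyne and gives the Z-alkene that lets the two chain ends meet in the next step; the carbinol centre is untouched.

Step 8
Reactants: 11 (4R,5Z,8S)-11-[(tert-butyldimethylsilyl)oxy]-2,8-dimethyl-7-methylideneundeca-1,5-dien-4-ol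
Product: 12 (1R)-4-[(2S)-5-[(tert-butyldimethylsilyl)oxy]pentan-2-yl]-5-methylcyclohexa-2,4-dien-1-ol
Conditions: second-generation Hoveyda–Grubbs catalyst RuCl2(H2IMes)(=CH-C6H4-2-Oi-Pr) (10 mol%), 1,4-benzoquinone (10 mol%), PhMe (5 mM), 70 °C, Ar sparge
Reagents that add atoms: none
Why: Ring-closing metathesis between the 2-methylallyl alkene and the terminal alkene of the Z-diene forms the six-membered ring with its tetrasubstituted alkene, with loss of ethene and no change at either stereocentre.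

Step 9
Reactants: 12 (1R)-4-[(2S)-5-[(tert-butyldimethylsilyl)oxy]pentan-2-yl]-5-methylcyclohexa-2,4-dien-1-ol
Product: 14 (1R)-4-[(2S)-5-[(tert-butyldimethylsilyl)oxy]pentan-2-yl]-5-methylcyclohexa-2,4-dien-1-yl 2-bromoprop-2-enoate, via dibromopropanoate ester 13 (not isolated)
Conditions: 2,3-dibromopropanoyl chloride, Et3N (3 equiv), CH2Cl2, −20 → 0 °C
Reagents that add atoms: 2,3-dibromopropanoyl chloride, BrCC(Br)C(Cl)=O
Why: O-acylation followed by Et3N-mediated E1cB loss of HBr gives the 2-bromoacrylate under basic, non-ionising conditions that keep the acid-sensitive dienol intact, with retention at the carbinol.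

Step 10
Reactants: 14 (1R)-4-[(2S)-5-[(tert-butyldimethylsilyl)oxy]pentan-2-yl]-5-methylcyclohexa-2,4-dien-1-yl 2-bromoprop-2-enoate
Product: 17 [(3aR,4S,7aR)-5-[(2S)-5-[(tert-butyldimethylsilyl)oxy]pentan-2-yl]-6-methyl-3-methylidene-2-oxo-2,3,3a,4,7,7a-hexahydro-1-benzofuran-4-yl] 3-methylbutanoate, via vinylpalladium bromide 15 (not isolated), via allylpalladium bromide 16 (not isolated)
Conditions: Pd2(dba)3 (2.5 mol%), P(2-furyl)3 (10 mol%), i-PrCH2CO2Cs (3 equiv), n-Bu4NBr (1 equiv), DMF, 30 °C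
Reagents that add atoms: cesium 3-methylbutanoate, [Cs+].CC(C)CC([O-])=O
Why: Proposed new method: a zerovalent-palladium carbo-acyloxylation of a 1,3-diene in which oxidative addition into the C–Br bond gives vinylpalladium 15, 5-exo syn-carbopalladation of the proximal ring alkene from the face of the tethering ester oxygen closes the cis-fused lactone (C3–C3a bond, C3a set from C7a) and leaves palladium on C4 of the π-allyl 16 on that same face, and 3-methylbutanoate then attacks the less substituted allyl terminus C4 from outside the metal (bromide and phosphine keep the carboxylate off palladium) anti to palladium, so the new C4–O bond is trans to the C3a–C3 bond and the tetrasubstituted C5=C6 alkene is regenerated; the closest known reaction type is the Heck/Tsuji–Trost three-component coupling of 1,3-dienes with vinyl or aryl halides and amine or stabilised-carbon nucleophiles, together with ester-tethered 5-exo carbopalladation to α-methylene-γ-butyrolactones, whereas intermolecular carboxylate capture on a cyclohexadienyl 2-bromoacrylate has not been shown.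

Step 11
Reactants: 17 [(3aR,4S,7aR)-5-[(2S)-5-[(tert-butyldimethylsilyl)oxy]pentan-2-yl]-6-methyl-3-methylidene-2-oxo-2,3,3a,4,7,7a-hexahydro-1-benzofuran-4-yl] 3-methylbutanoate
Product: 18 [(3aR,4S,7aR)-5-[(2S)-5-hydroxypentan-2-yl]-6-methyl-3-methylidene-2-oxo-2,3,3a,4,7,7a-hexahydro-1-benzofuran-4-yl] 3-methylbutanoate
Conditions: HF·pyridine, pyridine, THF, 0 °C → rt
Reagents that add atoms: none
Why: Buffered fluoride desilylation cleaves only the primary Si–O bond and leaves the ester, the α-methylene lactone and all four stereocentres untouched.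

**Compound list**

1 | (S)-citronellal, (3S)-3,7-dimethyloct-6-enal | O=CC[C@@H](C)CCC=C(C)C | starting material
2 | (3S)-3,7-dimethyl-2-methylideneoct-6-enal | O=CC(=C)[C@@H](C)CCC=C(C)C | intermediate
3 | (4S)-1,1-dibromo-4,8-dimethyl-3-methylidenenona-1,7-diene | BrC(Br)=CC(=C)[C@@H](C)CCC=C(C)C | intermediate
4 | (4S)-7,7-dibromo-4-methyl-5-methylidenehept-6-enal | O=CCC[C@H](C)C(=C)C=C(Br)Br | intermediate
5 | (4S)-7,7-dibromo-4-methyl-5-methylidenehept-6-en-1-ol | OCCC[C@H](C)C(=C)C=C(Br)Br | intermediate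
6 | tert-butyl{[(4S)-7,7-dibromo-4-methyl-5-methylidenehept-6-en-1-yl]oxy}dimethylsilane | CC(C)(C)[Si](C)(C)OCCC[C@H](C)C(=C)C=C(Br)Br | intermediate
7 | {(4S)-7-[(tert-butyldimethylsilyl)oxy]-4-methyl-3-methylidenehept-1-yn-1-yl}lithium | [Li]C#CC(=C)[C@@H](C)CCCO[Si](C)(C)C(C)(C)C | intermediate
8 | (5S)-8-[(tert-butyldimethylsilyl)oxy]-5-methyl-4-methylideneoct-2-ynal | O=CC#CC(=C)[C@@H](C)CCCO[Si](C)(C)C(C)(C)C | intermediate
9 | (4R,8S)-11-[(tert-butyldimethylsilyl)oxy]-2,8-dimethyl-7-methylideneundec-1-en-5-yn-4-yl diisopinocampheylborinate (Ipc groups of the (+)-series) | CC(=C)C[C@@H](OB([C@H]1C[C@H]2C[C@@H]([C@@H]1C)C2(C)C)[C@H]1C[C@H]2C[C@@H]([C@@H]1C)C2(C)C)C#CC(=C)[C@@H](C)CCCO[Si](C)(C)C(C)(C)C | intermediate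
10 | (4R,8S)-11-[(tert-butyldimethylsilyl)oxy]-2,8-dimethyl-7-methylideneundec-1-en-5-yn-4-ol | CC(=C)C[C@@H](O)C#CC(=C)[C@@H](C)CCCO[Si](C)(C)C(C)(C)C | intermediate
11 | (4R,5Z,8S)-11-[(tert-butyldimethylsilyl)oxy]-2,8-dimethyl-7-methylideneundeca-1,5-dien-4-ol | CC(=C)C[C@@H](O)/C=C\C(=C)[C@@H](C)CCCO[Si](C)(C)C(C)(C)C | intermediate
12 | (1R)-4-[(2S)-5-[(tert-butyldimethylsilyl)oxy]pentan-2-yl]-5-methylcyclohexa-2,4-dien-1-ol | O[C@H]1C=CC([C@@H](C)CCCO[Si](C)(C)C(C)(C)C)=C(C)C1 | intermediate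
13 | (1R)-4-[(2S)-5-[(tert-butyldimethylsilyl)oxy]pentan-2-yl]-5-methylcyclohexa-2,4-dien-1-yl 2,3-dibromopropanoate (both epimers at the CHBr carbon) | BrCC(Br)C(=O)O[C@H]1C=CC([C@@H](C)CCCO[Si](C)(C)C(C)(C)C)=C(C)C1 | intermediate
14 | (1R)-4-[(2S)-5-[(tert-butyldimethylsilyl)oxy]pentan-2-yl]-5-methylcyclohexa-2,4-dien-1-yl 2-bromoprop-2-enoate | C=C(Br)C(=O)O[C@H]1C=CC([C@@H](C)CCCO[Si](C)(C)C(C)(C)C)=C(C)C1 | intermediate
15 | vinylpalladium bromide from oxidative addition of 14 at C–Br (phosphine ligands omitted) | Br[Pd]C(=C)C(=O)O[C@H]1C=CC([C@@H](C)CCCO[Si](C)(C)C(C)(C)C)=C(C)C1 | intermediate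
16 | allylpalladium bromide after 5-exo insertion, drawn as the η1 form with palladium on C4 cis to the C3–C3a bond (phosphine ligands omitted) | C=C1C(=O)O[C@@H]2CC(C)=C([C@@H](C)CCCO[Si](C)(C)C(C)(C)C)[C@H]([Pd]Br)[C@H]12 | intermediate
17 | [(3aR,4S,7aR)-5-[(2S)-5-[(tert-butyldimethylsilyl)oxy]pentan-2-yl]-6-methyl-3-methylidene-2-oxo-2,3,3a,4,7,7a-hexahydro-1-benzofuran-4-yl] 3-methylbutanoate | C=C1C(=O)O[C@@H]2CC(C)=C([C@@H](C)CCCO[Si](C)(C)C(C)(C)C)[C@@H](OC(=O)CC(C)C)[C@H]12 | intermediate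
18 | [(3aR,4S,7aR)-5-[(2S)-5-hydroxypentan-2-yl]-6-methyl-3-methylidene-2-oxo-2,3,3a,4,7,7a-hexahydro-1-benzofuran-4-yl] 3-methylbutanoate (CNP0289409.1) | C=C1C(=O)O[C@@H]2CC(C)=C([C@@H](C)CCCO)[C@@H](OC(=O)CC(C)C)[C@H]12 | target

**Step count and risks**

Total: 11 steps. Longest linear sequence: 11 steps from 1.

Steps most likely to fail:

Step 3 (chemoselective ozonolysis). The dibromodiene alkene may be attacked alongside the prenyl alkene. Fallback, from 2 back to 6: ozonise at the enal stage, where the only other alkene is the strongly deactivated α-methylene aldehyde. Treating 2 with O3 and then NaBH4/CeCl3·7H2O reduces both aldehydes to (3S)-3-methyl-2-methylidenehexane-1,6-diol F1. MnO2 oxidises only the allylic alcohol to (3S)-6-hydroxy-3-methyl-2-methylidenehexanal F2. TBSCl/imidazole gives (3S)-6-[(tert-butyldimethylsilyl)oxy]-3-methyl-2-methylidenehexanal F3, and Corey–Fuchs olefination (CBr4, PPh3) of F3 gives 6.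

Step 8 (metathesis to a tetrasubstituted alkene inside a conjugated diene, giving an aromatisation-prone dienol). Fallback, from 11 to 17: defer ring closure until the lactone is in place.
- Hydroxyl-directed epoxidation of 11 with Ti(Oi-Pr)4/t-BuOOH, where allylic 1,3-strain of the Z-alkene favours the threo isomer, gives (1R)-1-[(2S,3R)-3-[(3S)-6-[(tert-butyldimethylsilyl)oxy]-3-methylhex-1-en-2-yl]oxiran-2-yl]-3-methylbut-3-en-1-ol F4.
- DCC/DMAP coupling with 2-(diethoxyphosphoryl)acetic acid gives the phosphonoacetate (1R)-1-[(2S,3R)-3-[(3S)-6-[(tert-butyldimethylsilyl)oxy]-3-methylhex-1-en-2-yl]oxiran-2-yl]-3-methylbut-3-en-1-yl 2-(diethoxyphosphoryl)acetate F5.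
- NaH in THF drives 5-exo opening of the epoxide by the phosphonate carbanion with inversion at the future C3a; paraformaldehyde then gives, by Horner–Wadsworth–Emmons olefination, (4S,5R)-4-[(1S,3S)-6-[(tert-butyldimethylsilyl)oxy]-1-hydroxy-3-methyl-2-methylidenehexyl]-3-methylidene-5-(2-methylprop-2-en-1-yl)oxolan-2-one F6.
- 3-Methylbutanoic anhydride/DMAP gives (1S,3S)-6-[(tert-butyldimethylsilyl)oxy]-3-methyl-2-methylidene-1-[(2R,3R)-4-methylidene-2-(2-methylprop-2-en-1-yl)-5-oxooxolan-3-yl]hexyl 3-methylbutanoate F7.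
- Ring-closing metathesis of F7 (second-generation Hoveyda–Grubbs catalyst), now on a non-conjugated diene held cis on the lactone, gives 17.

Step 10 (the new palladium cascade). Likely failure modes are ionisation of the dienyl ester with aromatisation, β-hydride elimination from the π-allyl to dienes, and attack at the tertiary terminus. Fallback with known chemistry, from 12 to 17:
- DCC/DMAP esterification of 12 with 2-(diethoxyphosphoryl)acetic acid gives (1R)-4-[(2S)-5-[(tert-butyldimethylsilyl)oxy]pentan-2-yl]-5-methylcyclohexa-2,4-dien-1-yl 2-(diethoxyphosphoryl)acetate F8.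
- Diazo transfer (4-acetamidobenzenesulfonyl azide, DBU) gives the corresponding 2-diazo-2-(diethoxyphosphoryl)acetate F9.
- Rh2(OAc)4-catalysed intramolecular cyclopropanation of the proximal ring alkene on the face of the ester oxygen gives the cyclopropane-fused α-phosphono lactone F10, whose phosphonate-bearing carbon is shared by the lactone and a cyclopropane spanning the former C2=C3 of the dienyl ring.
- Cesium 3-methylbutanoate in DMF opens this doubly activated vinylcyclopropane at the allylic carbon with inversion, so the ester ends trans to the lactone C–C bond. The phosphonate carbanion is then trapped with paraformaldehyde (Horner–Wadsworth–Emmons) to give 17.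

**Further compounds**

F1 | step 3 | (3S)-3-methyl-2-methylidenehexane-1,6-diol | OCC(=C)[C@@H](C)CCCO
F2 | step 3 | (3S)-6-hydroxy-3-methyl-2-methylidenehexanal | O=CC(=C)[C@@H](C)CCCO
F3 | step 3 | (3S)-6-[(tert-butyldimethylsilyl)oxy]-3-methyl-2-methylidenehexanal | O=CC(=C)[C@@H](C)CCCO[Si](C)(C)C(C)(C)C
F4 | step 8 | (1R)-1-[(2S,3R)-3-[(3S)-6-[(tert-butyldimethylsilyl)oxy]-3-methylhex-1-en-2-yl]oxiran-2-yl]-3-methylbut-3-en-1-ol | CC(=C)C[C@@H](O)[C@@H]1O[C@@H]1C(=C)[C@@H](C)CCCO[Si](C)(C)C(C)(C)C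
F5 | step 8 | (1R)-1-[(2S,3R)-3-[(3S)-6-[(tert-butyldimethylsilyl)oxy]-3-methylhex-1-en-2-yl]oxiran-2-yl]-3-methylbut-3-en-1-yl 2-(diethoxyphosphoryl)acetate | CCOP(=O)(OCC)CC(=O)O[C@H](CC(C)=C)[C@@H]1O[C@@H]1C(=C)[C@@H](C)CCCO[Si](C)(C)C(C)(C)C
F6 | step 8 | (4S,5R)-4-[(1S,3S)-6-[(tert-butyldimethylsilyl)oxy]-1-hydroxy-3-methyl-2-methylidenehexyl]-3-methylidene-5-(2-methylprop-2-en-1-yl)oxolan-2-one | C=C1C(=O)O[C@H](CC(C)=C)[C@@H]1[C@H](O)C(=C)[C@@H](C)CCCO[Si](C)(C)C(C)(C)C
F7 | step 8 | (1S,3S)-6-[(tert-butyldimethylsilyl)oxy]-3-methyl-2-methylidene-1-[(2R,3R)-4-methylidene-2-(2-methylprop-2-en-1-yl)-5-oxooxolan-3-yl]hexyl 3-methylbutanoate | C=C1C(=O)O[C@H](CC(C)=C)[C@@H]1[C@H](OC(=O)CC(C)C)C(=C)[C@@H](C)CCCO[Si](C)(C)C(C)(C)C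
F8 | step 10 | (1R)-4-[(2S)-5-[(tert-butyldimethylsilyl)oxy]pentan-2-yl]-5-methylcyclohexa-2,4-dien-1-yl 2-(diethoxyphosphoryl)acetate | CCOP(=O)(OCC)CC(=O)O[C@H]1C=CC([C@@H](C)CCCO[Si](C)(C)C(C)(C)C)=C(C)C1
F9 | step 10 | (1R)-4-[(2S)-5-[(tert-butyldimethylsilyl)oxy]pentan-2-yl]-5-methylcyclohexa-2,4-dien-1-yl 2-diazo-2-(diethoxyphosphoryl)acetate | CCOP(=O)(OCC)C(=[N+]=[N-])C(=O)O[C@H]1C=CC([C@@H](C)CCCO[Si](C)(C)C(C)(C)C)=C(C)C1
F10 | step 10 | cyclopropane-fused α-(diethoxyphosphoryl) lactone: lactone α-carbon bonded to both former C2 and C3 of the dienyl ring on the face of the ring oxygen, tetrasubstituted alkene and (2S)-silyloxypentyl side chain unchanged | O=C1O[C@@H]2CC(C)=C([C@@H](C)CCCO[Si](C)(C)C(C)(C)C)[C@H]3[C@@H]2[C@@]13P(=O)(OCC)OCC
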